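Tangeretin is cut through ring A. Its carbons C5 to C8 all carry oxygen and are traced to the four carbons of dimethyl squarate, while the C4a=C8a edge, flanked by C4 and O1, is the enol ether double bond of a dihydropyran that already holds ring B at C2 and a masked carbonyl at C4. The precursor is the tertiary cyclobutenol formed when the C6-lithiated dihydropyran adds to one squarate carbonyl. Heating opens its four-membered ring to a dienylketene that closes the C5-C4a bond and aromatises, so the fully substituted ring A appears in one operation with every oxygen in place. Methylation and oxidation of ring C complete the flavone.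

Key step: step 5

Remark: the target is achiral and every sp3 centre of the intermediates is erased before the end, so racemates and diastereomer mixtures are carried on and their SMILES bear no stereodescriptors; only the double bonds of 2 and 11 are specified.

Step 1
Reactants: 1 4-methoxybenzaldehyde; 2 (E)-1-methoxy-3-(trimethylsilyloxy)buta-1,3-diene (1.5 equiv)
Product: 4 racemic 2-(4-methoxyphenyl)-2,3-dihydro-4H-pyran-4-one, via silyl enol ether cycloadduct 3 (not isolated)
Conditions: ZnCl2 (0.5 equiv), THF, rt; then 0.1 M aq HCl, THF, 0 °C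
Reagents that add atoms: none
Why: Hetero-Diels-Alder reaction: ZnCl2 activates the aldehyde towards the electron-rich siloxydiene, whose polarity puts the carbonyl oxygen on the methoxy-bearing terminus, and dilute acid then hydrolyses the silyl enol ether of 3 and expels methanol by beta-elimination, C2 being formed as a racemate because no chiral element is present.

Step 2
Reactants: 4 racemic 2-(4-methoxyphenyl)-2,3-dihydro-4H-pyran-4-one
Product: 5 racemic 2-(4-methoxyphenyl)-3,4-dihydro-2H-pyran-4-ol (cis-2,4 isomer expected to prevail)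
Conditions: NaBH4, CeCl3·7H2O, MeOH-CH2Cl2, -78 °C; sat. aq NaHCO3
Reagents that add atoms: none
Why: Luche reduction: the hard alkoxyborohydride generated with CeCl3 in methanol attacks the carbonyl carbon and not the vinylogous ester terminus C6, axial delivery of hydride to the half-chair with an equatorial aryl group should favour the cis-2,4 alcohol, and low temperature with a bicarbonate quench prevents allylic solvolysis.

Step 3
Reactants: 5 racemic 2-(4-methoxyphenyl)-3,4-dihydro-2H-pyran-4-ol
Product: 6 racemic 2-(4-methoxyphenyl)-4-(triisopropylsilyloxy)-3,4-dihydro-2H-pyran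
Conditions: TIPSCl, imidazole, DMAP (cat.), DMF, rt
Reagents that add atoms: triisopropylsilyl chloride, CC(C)[Si](Cl)(C(C)C)C(C)C
Why: Imidazole-promoted silylation of a secondary alcohol, run base-buffered and free of Lewis acid so that the allylic C4-O bond does not ionise; the triisopropylsilyl group offers no Si-CH3 hydrogens to t-BuLi, tolerates 110 °C and carbonate, and leaves the configuration at C4 untouched.

Step 4
Reactants: 6 racemic 2-(4-methoxyphenyl)-4-(triisopropylsilyloxy)-3,4-dihydro-2H-pyran; 7 dimethyl squarate (3,4-dimethoxycyclobut-3-ene-1,2-dione)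
Product: 10 4-hydroxy-2,3-dimethoxy-4-[2-(4-methoxyphenyl)-4-(triisopropylsilyloxy)-3,4-dihydro-2H-pyran-6-yl]cyclobut-2-en-1-one (diastereomer mixture), via 6-lithio dihydropyran 8 (not isolated), via lithium alkoxide 9 (not isolated)
Conditions: t-BuLi (1.2 equiv), pentane-THF (ca. 10:1 v/v), -78 to 0 °C; diluted with THF and cannulated into 7 (1.5 equiv), THF, -78 °C; sat. aq NH4Cl, -78 °C; Et3N-deactivated silica
Reagents that add atoms: none
Why: Alpha-lithiation of a cyclic enol ether followed by 1,2-addition of the vinyllithium to a squarate carbonyl, both standard operations: t-BuLi docks on O1 and in a weakly polar medium should remove the unhindered sp2 C6-H faster than the tertiary C2-H, whose delocalised benzylic anion is disfavoured by the para-methoxy group and by poor solvation, surplus base is consumed by THF at 0 °C, inverse addition to the symmetric diester prevents double addition, and the new carbinol centre forms without control because step 5 erases it.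

Step 5
Reactants: 10 4-hydroxy-2,3-dimethoxy-4-[2-(4-methoxyphenyl)-4-(triisopropylsilyloxy)-3,4-dihydro-2H-pyran-6-yl]cyclobut-2-en-1-one
Product: 13 5,8-dihydroxy-6,7-dimethoxy-2-(4-methoxyphenyl)-4-(triisopropylsilyloxy)chroman, via dienylketene 11 (not isolated), via cyclohexadienone 12 (not isolated)
Conditions: toluene (degassed, 0.02 M), Ar, 110 °C, base-washed glassware; solvent removed under Ar, crude product used at once
Reagents that add atoms: none
Why: Heat opens the cyclobutenone of 10 by a conrotatory four-electron electrocyclic reaction that breaks the bond between the carbinol carbon and the carbonyl carbon and gives the (Z)-dienylketene 11, which closes by a disrotatory six-electron electrocyclisation (ketene carbon onto the hydrogen-bearing carbon C5 of the dihydropyran) to dienone 12 and then tautomerises irreversibly to the aromatic hydroquinone 13. The closest known reaction type is the Moore rearrangement of 4-alkenyl-4-hydroxycyclobutenones derived from squarate esters, a class that includes adducts of alpha-lithiated cyclic enol ethers. One ring is closed, the six-membered carbocyclic ring A, by 6-pi electrocyclisation that forms the C5-C4a bond and fuses the new ring to ring C along C4a-C8a. No lasting stereocentre arises, because the carbinol carbon is flattened in the ring opening and C4a of 12 becomes sp2 on tautomerisation, while C2 and C4 are only spectators. The step needs torquoselectivity, hydroxyl turning outward and dihydropyranyl inward so that the ketene ends up cis to the C=C bond, and the donor hydroxyl group on the breaking sp3 carbon secures this. Regiochemistry is fixed by the substrate, since the two carbonyls of the squarate were equivalent and the enol ether has a single beta carbon, and degassed solvent in base-washed glass keeps the air-sensitive product and the acid-sensitive enol ether intact.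

Step 6
Reactants: 13 5,8-dihydroxy-6,7-dimethoxy-2-(4-methoxyphenyl)-4-(triisopropylsilyloxy)chroman
Product: 14 5,6,7,8-tetramethoxy-2-(4-methoxyphenyl)-4-(triisopropylsilyloxy)chroman
Conditions: MeI (6 equiv), K2CO3 (6 equiv), DMF (degassed), Ar, rt
Reagents that add atoms: iodomethane, CI
Why: Williamson-type O-methylation of both phenoxides at a stage where C4 is still sp3, so that the 5-hydroxyl is not tied up in a hydrogen bond to a C4 carbonyl, while exclusion of air keeps the hydroquinone from going to the quinone and room temperature holds back loss of silanolate from C4.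

Step 7
Reactants: 14 5,6,7,8-tetramethoxy-2-(4-methoxyphenyl)-4-(triisopropylsilyloxy)chroman
Product: 15 5,6,7,8-tetramethoxy-2-(4-methoxyphenyl)chroman-4-ol
Conditions: Bu4NF, THF, 0 °C to rt; pH 7 buffer; Et3N-deactivated silica
Reagents that add atoms: none
Why: Fluoride-driven cleavage of the Si-O bond, paid for by the strong Si-F bond, under basic conditions that spare the aryl methyl ethers and give the acid-labile benzylic alcohol no chance to ionise; C4 keeps its (irrelevant) configuration.

Step 8
Reactants: 15 5,6,7,8-tetramethoxy-2-(4-methoxyphenyl)chroman-4-ol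
Product: 16 racemic 5,6,7,8-tetramethoxy-2-(4-methoxyphenyl)chroman-4-one (5,6,7,8,4'-pentamethoxyflavanone)
Conditions: Pr4N[RuO4] (5 mol %), NMO, 4 Å MS, CH2Cl2, rt
Reagents that add atoms: none
Why: Ley-Griffith oxidation, catalytic perruthenate with NMO as terminal oxidant, converts the secondary benzylic alcohol into the ketone in an acid-free medium, which matters because a C4 cation would be strongly stabilised by O1 and by the 5- and 7-methoxy groups; the C4 stereocentre is removed.

Step 9
Reactants: 16 racemic 5,6,7,8-tetramethoxy-2-(4-methoxyphenyl)chroman-4-one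
Product: 18 tangeretin (5,6,7,8-tetramethoxy-2-(4-methoxyphenyl)-4H-chromen-4-one), via 3-iodoflavanone 17 (not isolated)
Conditions: I2 (10 mol %), DMSO, 120 °C
Reagents that add atoms: none
Why: Iodine-DMSO dehydrogenation of a flavanone: the enol is iodinated at C3, HI is lost across C2-C3 to give the conjugated pyranone, and DMSO reoxidises HI to I2 so that the acid level stays too low to cleave the 5-methoxy group; the last stereocentre C2 becomes sp2.

Compound list
1 | 4-methoxybenzaldehyde | COc1ccc(C=O)cc1 | starting material
2 | (E)-1-methoxy-3-(trimethylsilyloxy)buta-1,3-diene | CO/C=C/C(=C)O[Si](C)(C)C | starting material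
3 | 2-methoxy-6-(4-methoxyphenyl)-4-(trimethylsilyloxy)-5,6-dihydro-2H-pyran | COC1C=C(O[Si](C)(C)C)CC(c2ccc(OC)cc2)O1 | intermediate
4 | 2-(4-methoxyphenyl)-2,3-dihydro-4H-pyran-4-one (racemic) | COc1ccc(C2CC(=O)C=CO2)cc1 | intermediate
5 | 2-(4-methoxyphenyl)-3,4-dihydro-2H-pyran-4-ol (racemic, mainly cis expected) | COc1ccc(C2CC(O)C=CO2)cc1 | intermediate
6 | 2-(4-methoxyphenyl)-4-(triisopropylsilyloxy)-3,4-dihydro-2H-pyran (racemic) | COc1ccc(C2CC(O[Si](C(C)C)(C(C)C)C(C)C)C=CO2)cc1 | intermediate
7 | dimethyl squarate | COC1=C(OC)C(=O)C1=O | starting material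
8 | [2-(4-methoxyphenyl)-4-(triisopropylsilyloxy)-3,4-dihydro-2H-pyran-6-yl]lithium | [Li]C1=CC(O[Si](C(C)C)(C(C)C)C(C)C)CC(c2ccc(OC)cc2)O1 | intermediate
9 | lithium alkoxide of 10 | COc1ccc(C2CC(O[Si](C(C)C)(C(C)C)C(C)C)C=C(C3(O[Li])C(OC)=C(OC)C3=O)O2)cc1 | intermediate
10 | 4-hydroxy-2,3-dimethoxy-4-[2-(4-methoxyphenyl)-4-(triisopropylsilyloxy)-3,4-dihydro-2H-pyran-6-yl]cyclobut-2-en-1-one | COc1ccc(C2CC(O[Si](C(C)C)(C(C)C)C(C)C)C=C(C3(O)C(OC)=C(OC)C3=O)O2)cc1 | intermediate
11 | (Z)-4-hydroxy-2,3-dimethoxy-4-[2-(4-methoxyphenyl)-4-(triisopropylsilyloxy)-3,4-dihydro-2H-pyran-6-yl]buta-1,3-dien-1-one (ketene cis to the pyranyl group) | O=C=C(OC)/C(OC)=C(/O)C1=CC(O[Si](C(C)C)(C(C)C)C(C)C)CC(c2ccc(OC)cc2)O1 | intermediate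
12 | 8-hydroxy-6,7-dimethoxy-2-(4-methoxyphenyl)-4-(triisopropylsilyloxy)-2,3,4,4a-tetrahydro-5H-chromen-5-one | COc1ccc(C2CC(O[Si](C(C)C)(C(C)C)C(C)C)C3C(=O)C(OC)=C(OC)C(O)=C3O2)cc1 | intermediate
13 | 5,8-dihydroxy-6,7-dimethoxy-2-(4-methoxyphenyl)-4-(triisopropylsilyloxy)chroman | COc1ccc(C2CC(O[Si](C(C)C)(C(C)C)C(C)C)c3c(O)c(OC)c(OC)c(O)c3O2)cc1 | intermediate
14 | 5,6,7,8-tetramethoxy-2-(4-methoxyphenyl)-4-(triisopropylsilyloxy)chroman | COc1ccc(C2CC(O[Si](C(C)C)(C(C)C)C(C)C)c3c(OC)c(OC)c(OC)c(OC)c3O2)cc1 | intermediate
15 | 5,6,7,8-tetramethoxy-2-(4-methoxyphenyl)chroman-4-ol | COc1ccc(C2CC(O)c3c(OC)c(OC)c(OC)c(OC)c3O2)cc1 | intermediate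
16 | 5,6,7,8,4'-pentamethoxyflavanone (racemic) | COc1ccc(C2CC(=O)c3c(OC)c(OC)c(OC)c(OC)c3O2)cc1 | intermediate
17 | 3-iodo-5,6,7,8-tetramethoxy-2-(4-methoxyphenyl)chroman-4-one | COc1ccc(C2Oc3c(OC)c(OC)c(OC)c(OC)c3C(=O)C2I)cc1 | intermediate
18 | tangeretin | COc1ccc(-c2cc(=O)c3c(OC)c(OC)c(OC)c(OC)c3o2)cc1 | target

Total step count: 9. Longest linear sequence: 9 steps (1 to 18); 7 is bought and enters in step 4.

Steps most likely to fail

Step 4.
- **Risk:** Deprotonation at the benzylic C2-H, or ortho to the methoxy group of ring B, may compete with the vinylic lithiation. Leftover alkyllithium may attack the squarate. Traces of acid during work-up may protonate the enol ether and set off a pinacol-type enlargement of the four-membered ring.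
- **Fallback:** It sets out from 6 and makes the C6 anion regiospecifically. PhSO2H in CH2Cl2 at rt adds across the enol ether to give the anomeric sulfone 2-(4-methoxyphenyl)-6-(phenylsulfonyl)-4-(triisopropylsilyloxy)tetrahydropyran F1, whose C6-H is now by far the most acidic hydrogen. Treatment with n-BuLi (THF, -78 °C) and then Bu3SnCl gives 2-(4-methoxyphenyl)-6-(phenylsulfonyl)-6-(tributylstannyl)-4-(triisopropylsilyloxy)tetrahydropyran F2. This loses sulfinic acid with i-Pr2NEt in refluxing CHCl3 to give tributyl[2-(4-methoxyphenyl)-4-(triisopropylsilyloxy)-3,4-dihydro-2H-pyran-6-yl]stannane F3. Tin-lithium exchange with exactly one equivalent of n-BuLi (THF, -78 °C) delivers the vinyllithium free of excess base.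
- **Return:** The route is rejoined at 8.

Step 5.
- **Risk:** The free tertiary hydroxyl may capture the ketene after rotation in the wrong sense. Silanol may be lost thermally from C4 next to the new 5-hydroxyl. The very electron-rich product may degrade oxidatively at reflux.
- **Fallback:** It sets out from 9, which is not quenched but methylated in the flask with MeOTf (-78 °C to rt). This gives 2,3,4-trimethoxy-4-[2-(4-methoxyphenyl)-4-(triisopropylsilyloxy)-3,4-dihydro-2H-pyran-6-yl]cyclobut-2-en-1-one F4. The methoxy group is also a donor and turns outward, and it cannot add to the ketene. The same thermolysis in toluene therefore gives the air-stable monophenol 5-hydroxy-6,7,8-trimethoxy-2-(4-methoxyphenyl)-4-(triisopropylsilyloxy)chroman F5. A single methylation (MeI, K2CO3, DMF) follows.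
- **Return:** The route is rejoined at 14.

Step 6.
- **Risk:** The hydroquinone dianion may be oxidised by air under base. Alkylation of the crowded 5-oxygen may be slow. The 5-phenoxide may expel silanolate from C4.
- **Fallback:** It sets out from 13 and turns the oxidation into a purification handle. Ag2O in Et2O gives the stable, chromatographable 6,7-dimethoxy-2-(4-methoxyphenyl)-4-(triisopropylsilyloxy)chroman-5,8-dione F6. Two-phase reductive methylation (Na2S2O4, aq KOH, Me2SO4, Bu4NBr, THF-H2O) then regenerates 13 only in the presence of reductant and alkylating agent.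
- **Return:** The route is rejoined at 14.

Further compounds
F1 | step 4 | 2-(4-methoxyphenyl)-6-(phenylsulfonyl)-4-(triisopropylsilyloxy)tetrahydropyran | COc1ccc(C2CC(O[Si](C(C)C)(C(C)C)C(C)C)CC(S(=O)(=O)c3ccccc3)O2)cc1
F2 | step 4 | 2-(4-methoxyphenyl)-6-(phenylsulfonyl)-6-(tributylstannyl)-4-(triisopropylsilyloxy)tetrahydropyran | COc1ccc(C2CC(O[Si](C(C)C)(C(C)C)C(C)C)CC([Sn](CCCC)(CCCC)CCCC)(S(=O)(=O)c3ccccc3)O2)cc1
F3 | step 4 | tributyl[2-(4-methoxyphenyl)-4-(triisopropylsilyloxy)-3,4-dihydro-2H-pyran-6-yl]stannane | COc1ccc(C2CC(O[Si](C(C)C)(C(C)C)C(C)C)C=C([Sn](CCCC)(CCCC)CCCC)O2)cc1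
F4 | step 5 | 2,3,4-trimethoxy-4-[2-(4-methoxyphenyl)-4-(triisopropylsilyloxy)-3,4-dihydro-2H-pyran-6-yl]cyclobut-2-en-1-one | COc1ccc(C2CC(O[Si](C(C)C)(C(C)C)C(C)C)C=C(C3(OC)C(OC)=C(OC)C3=O)O2)cc1
F5 | step 5 | 5-hydroxy-6,7,8-trimethoxy-2-(4-methoxyphenyl)-4-(triisopropylsilyloxy)chroman | COc1ccc(C2CC(O[Si](C(C)C)(C(C)C)C(C)C)c3c(O)c(OC)c(OC)c(OC)c3O2)cc1
F6 | step 6 | 6,7-dimethoxy-2-(4-methoxyphenyl)-4-(triisopropylsilyloxy)chroman-5,8-dione | COc1ccc(C2CC(O[Si](C(C)C)(C(C)C)C(C)C)C3=C(O2)C(=O)C(OC)=C(OC)C3=O)cc1
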